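**Plan**

- Ring A (C1 pentanoyl, C2 OH, C3 CH3, C4 OH, C5 CH2 to ring B, C6 OH) has its three oxygens on alternate carbons and a carbon substituent on each carbon between them, the pattern of a folded tetraketide. The retrosynthesis therefore removes the two ring B benzyl groups and then opens ring A at C1–C2 to the linear 3,5,7-trioxo ester 16.
- The chain is then cut at the bond from chain C4 to the bridging CH2 (enolate alkylation by ring B bromide 9) and at chain C4–C5 (γ-acylation of the dianion of methyl 2-methylacetoacetate by a dioxolane-masked 3-oxoheptanoate).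
- Forward: ring B is finished first from 2,4,6-trihydroxytoluene (acylation, O-methylation, formylation, benzylation, reduction, bromination). The C1–C11 chain is built in two steps and joined to ring B by C-alkylation. The ketal is removed, ring A is closed with Mg(OMe)2 and the benzyl ethers are hydrogenolysed.
- Stereochemistry: the target has no stereocentre; the two epimerizable centres of the open chain (C2, C4) disappear when ring A aromatizes.

Key step: step 11

Remark: chain numbering in 14–16 takes the ester carbon as C1 and the butyl terminus as C11. These polycarbonyl compounds are mixtures of enol tautomers and, for 15 and 16, of epimers at C2 and C4; they are drawn as all-keto forms without stereodescriptors. Compounds 1, 2, 10 and 12 are taken as commercial.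

**Route**

Step 1
Reactants: 1 2,4,6-trihydroxytoluene; 2 butanoyl chloride
Product: 3 1-(2,4,6-trihydroxy-3-methylphenyl)butan-1-one
Conditions: AlCl3 (3.5 equiv), PhNO2/CH2Cl2, 0 °C to rt; then ice/aq. HCl
Reagents that add atoms: none
Why: Friedel–Crafts C-acylation of the symmetrical, strongly activated phloroglucinol ring at one of its two equivalent free positions, the first acyl group deactivating the ring against a second acylation.

Step 2
Reactants: 3 1-(2,4,6-trihydroxy-3-methylphenyl)butan-1-one
Product: 4 1-(2,6-dihydroxy-4-methoxy-3-methylphenyl)butan-1-one (aspidinol)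
Conditions: Me2SO4 (1.0 equiv), K2CO3 (1.1 equiv), acetone, rt
Reagents that add atoms: dimethyl sulfate, COS(=O)(=O)OC
Why: Williamson O-methylation selective for the hydroxyl para to the ketone, the only one not held in a hydrogen bond to the carbonyl and the most acidic, so that one equivalent of dimethyl sulfate should stop at the monomethyl ether.

Step 3
Reactants: 4 1-(2,6-dihydroxy-4-methoxy-3-methylphenyl)butan-1-one
Product: 6 3-butanoyl-2,4-dihydroxy-6-methoxy-5-methylbenzaldehyde, via aryl iminium salt 5 (not isolated)
Conditions: POCl3, DMF, EtOAc, 0 °C to rt; then H2O, 50 °C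
Reagents that add atoms: N,N-dimethylformamide, CN(C)C=O; water, O
Why: Vilsmeier–Haack formylation at the single remaining ring CH, which lies ortho or para to three oxygen donors, followed by hydrolysis of iminium salt 5 to the aldehyde.

Step 4
Reactants: 6 3-butanoyl-2,4-dihydroxy-6-methoxy-5-methylbenzaldehyde
Product: 7 2,4-bis(benzyloxy)-3-butanoyl-6-methoxy-5-methylbenzaldehyde
Conditions: BnBr (2.5 equiv), K2CO3, n-Bu4NI (cat.), DMF, 60 °C
Reagents that add atoms: benzyl bromide, BrCc1ccccc1
Why: Williamson etherification of both chelated phenols, O-alkylation being favoured by a carbonate base in a dipolar aprotic solvent and by the fact that every ring carbon is substituted, so that C-benzylation would have to dearomatize the ring.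

Step 5
Reactants: 7 2,4-bis(benzyloxy)-3-butanoyl-6-methoxy-5-methylbenzaldehyde
Product: 8 1-[2,6-bis(benzyloxy)-3-(hydroxymethyl)-4-methoxy-5-methylphenyl]butan-1-one
Conditions: NaBH4, THF/MeOH, −20 to 0 °C; then H2O
Reagents that add atoms: none
Why: chemoselective borohydride reduction of the aldehyde, the aryl ketone being flanked by two benzyloxy groups, twisted out of conjugation and far slower to accept hydride at low temperature.

Step 6
Reactants: 8 1-[2,6-bis(benzyloxy)-3-(hydroxymethyl)-4-methoxy-5-methylphenyl]butan-1-one
Product: 9 1-[2,6-bis(benzyloxy)-3-(bromomethyl)-4-methoxy-5-methylphenyl]butan-1-one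
Conditions: CBr4, PPh3, CH2Cl2, 0 °C; used at once without chromatography
Reagents that add atoms: tetrabromomethane, BrC(Br)(Br)Br
Why: Appel bromination under neutral conditions, which spares the benzyl ethers and the ketone, while the hexasubstituted ring has no free position for Friedel–Crafts self-alkylation of this easily ionized bromide.

Step 7
Reactants: 10 methyl 3-oxoheptanoate
Product: 11 methyl 2-(2-butyl-1,3-dioxolan-2-yl)acetate
Conditions: ethane-1,2-diol, p-TsOH·H2O (cat.), toluene, reflux, Dean–Stark
Reagents that add atoms: ethane-1,2-diol, OCCO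
Why: acid-catalysed dioxolane formation at the ketone with azeotropic removal of water, masking the future C7 carbonyl so that only one 1,3-diketone methylene exists at the alkylation stage.

Step 8
Reactants: 12 methyl 2-methyl-3-oxobutanoate; 11 methyl 2-(2-butyl-1,3-dioxolan-2-yl)acetate
Product: 14 methyl 6-(2-butyl-1,3-dioxolan-2-yl)-2-methyl-3,5-dioxohexanoate, via sodium lithium dianion 13 (not isolated)
Conditions: 12 (2.1 equiv), NaH, THF, 0 °C; n-BuLi, 0 °C; then 11 (1.0 equiv), −78 to 0 °C; AcOH quench
Reagents that add atoms: none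
Why: Claisen acylation of a β-keto ester dianion at its γ-carbon by an ester (Huckin–Weiler dianion chemistry), with a second equivalent of dianion 13 to deprotonate the 3,5-dioxo ester as it forms and an acetic acid quench that keeps the dioxolane intact.

Step 9
Reactants: 14 methyl 6-(2-butyl-1,3-dioxolan-2-yl)-2-methyl-3,5-dioxohexanoate; 9 1-[2,6-bis(benzyloxy)-3-(bromomethyl)-4-methoxy-5-methylphenyl]butan-1-one
Product: 15 methyl 4-{[2,4-bis(benzyloxy)-3-butanoyl-6-methoxy-5-methylphenyl]methyl}-6-(2-butyl-1,3-dioxolan-2-yl)-2-methyl-3,5-dioxohexanoate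
Conditions: K2CO3, acetone, rt (14 in slight excess)
Reagents that add atoms: none
Why: classical C-alkylation of a β-diketone potassium enolate by a reactive benzylic bromide at C4, the most acidic site between the two ketones, under conditions that leave the aryl ketone, ester and dioxolane untouched, whereas C2 is less acidic and would have to become quaternary.

Step 10
Reactants: 15 methyl 4-{[2,4-bis(benzyloxy)-3-butanoyl-6-methoxy-5-methylphenyl]methyl}-6-(2-butyl-1,3-dioxolan-2-yl)-2-methyl-3,5-dioxohexanoate
Product: 16 methyl 4-{[2,4-bis(benzyloxy)-3-butanoyl-6-methoxy-5-methylphenyl]methyl}-2-methyl-3,5,7-trioxoundecanoate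
Conditions: p-TsOH·H2O (cat.), acetone/H2O, rt
Reagents that add atoms: water, O
Why: acid-catalysed ketal hydrolysis under conditions too mild to cleave the benzyl ethers or the ester or to dehydrate the triketone to a pyranone.

Step 11
Reactants: 16 methyl 4-{[2,4-bis(benzyloxy)-3-butanoyl-6-methoxy-5-methylphenyl]methyl}-2-methyl-3,5,7-trioxoundecanoate
Product: 18 1-[3-{[2,4-bis(benzyloxy)-3-butanoyl-6-methoxy-5-methylphenyl]methyl}-2,4,6-trihydroxy-5-methylphenyl]pentan-1-one, via cyclohexane-1,3,5-trione 17 (not isolated)
Conditions: Mg(OMe)2 (excess, commercial solution), MeOH, rt to reflux; then cold 1 M HCl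
Reagents that add atoms: none
Why: Mg(OMe)2 turns 16 into a magnesium-chelated polyenolate whose C5/C7 diketone enolate adds through its central carbon (chain C6) to the C1 ester carbonyl; loss of methoxide forms the C1–C6 bond (C1–C2 of ring A) and gives trione 17, which tautomerizes irreversibly to the hexasubstituted phloroglucinol. The closest known reaction is the Claisen-mode (Dieckmann-type) cyclization of 3,5,7-triketo esters, and of the pyranones derived from them, to acylphloroglucinols under Mg(OMe)2, the laboratory counterpart of the polyketide Claisen fold. Ring A closes as a six-membered carbocycle by 6-exo-trig attack on the ester carbonyl; no stereocentre is created, and the epimeric centres at chain C2 and C4 become aromatic carbons. The step needs Claisen-mode selectivity: the aldol adduct from C2 attacking C7 has a quaternary C2 and cannot aromatize, so it reverts; the pyranone from O-acylation is reopened by methoxide; magnesium chelation of the 1,3-dicarbonyl units directs C-acylation; aromatization of 17 is then the only irreversible exit. Ring B carries no free phenol, so the base cannot expel the chain through a quinone methide and the methylene bridge survives.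

Step 12
Reactants: 18 1-[3-{[2,4-bis(benzyloxy)-3-butanoyl-6-methoxy-5-methylphenyl]methyl}-2,4,6-trihydroxy-5-methylphenyl]pentan-1-one
Product: 19 1-[3-{[3-butanoyl-2,4-dihydroxy-6-methoxy-5-methylphenyl]methyl}-2,4,6-trihydroxy-5-methylphenyl]pentan-1-one (CNP0210501.0)
Conditions: H2 (1 atm), Pd/C, EtOAc, rt
Reagents that add atoms: none
Why: hydrogenolysis of the two aryl benzyl ethers over palladium under neutral conditions, which leaves the hydrogen-bonded aryl ketones and the diarylmethane bridge intact and avoids the base-induced scrambling known for methylene-bridged phloroglucinols.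

**Compound list**

1 | 2,4,6-trihydroxytoluene (2-methylbenzene-1,3,5-triol) | Cc1c(O)cc(O)cc1O | starting material
2 | butanoyl chloride | CCCC(=O)Cl | starting material
3 | 1-(2,4,6-trihydroxy-3-methylphenyl)butan-1-one | CCCC(=O)c1c(O)cc(O)c(C)c1O | intermediate
4 | 1-(2,6-dihydroxy-4-methoxy-3-methylphenyl)butan-1-one (aspidinol) | CCCC(=O)c1c(O)cc(OC)c(C)c1O | intermediate
5 | N-[(3-butanoyl-2,4-dihydroxy-6-methoxy-5-methylphenyl)methylidene]-N-methylmethanaminium dichlorophosphate | CCCC(=O)c1c(O)c(C=[N+](C)C)c(OC)c(C)c1O.[O-]P(=O)(Cl)Cl | intermediate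
6 | 3-butanoyl-2,4-dihydroxy-6-methoxy-5-methylbenzaldehyde | CCCC(=O)c1c(O)c(C=O)c(OC)c(C)c1O | intermediate
7 | 2,4-bis(benzyloxy)-3-butanoyl-6-methoxy-5-methylbenzaldehyde | CCCC(=O)c1c(OCc2ccccc2)c(C=O)c(OC)c(C)c1OCc1ccccc1 | intermediate
8 | 1-[2,6-bis(benzyloxy)-3-(hydroxymethyl)-4-methoxy-5-methylphenyl]butan-1-one | CCCC(=O)c1c(OCc2ccccc2)c(CO)c(OC)c(C)c1OCc1ccccc1 | intermediate
9 | 1-[2,6-bis(benzyloxy)-3-(bromomethyl)-4-methoxy-5-methylphenyl]butan-1-one | CCCC(=O)c1c(OCc2ccccc2)c(CBr)c(OC)c(C)c1OCc1ccccc1 | intermediate
10 | methyl 3-oxoheptanoate | CCCCC(=O)CC(=O)OC | starting material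
11 | methyl 2-(2-butyl-1,3-dioxolan-2-yl)acetate | CCCCC1(CC(=O)OC)OCCO1 | intermediate
12 | methyl 2-methyl-3-oxobutanoate | CC(=O)C(C)C(=O)OC | starting material
13 | sodium lithium 1-methoxy-2-methylbuta-1,3-diene-1,3-diolate (dianion of 12) | C=C([O-])C(C)=C([O-])OC.[Na+].[Li+] | intermediate
14 | methyl 6-(2-butyl-1,3-dioxolan-2-yl)-2-methyl-3,5-dioxohexanoate | COC(=O)C(C)C(=O)CC(=O)CC1(CCCC)OCCO1 | intermediate
15 | methyl 4-{[2,4-bis(benzyloxy)-3-butanoyl-6-methoxy-5-methylphenyl]methyl}-6-(2-butyl-1,3-dioxolan-2-yl)-2-methyl-3,5-dioxohexanoate (epimer mixture) | COC(=O)C(C)C(=O)C(Cc1c(OCc2ccccc2)c(C(=O)CCC)c(OCc2ccccc2)c(C)c1OC)C(=O)CC1(CCCC)OCCO1 | intermediate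
16 | methyl 4-{[2,4-bis(benzyloxy)-3-butanoyl-6-methoxy-5-methylphenyl]methyl}-2-methyl-3,5,7-trioxoundecanoate (epimer and enol mixture) | CCCCC(=O)CC(=O)C(Cc1c(OCc2ccccc2)c(C(=O)CCC)c(OCc2ccccc2)c(C)c1OC)C(=O)C(C)C(=O)OC | intermediate
17 | 2-{[2,4-bis(benzyloxy)-3-butanoyl-6-methoxy-5-methylphenyl]methyl}-4-methyl-6-pentanoylcyclohexane-1,3,5-trione | CCCCC(=O)C1C(=O)C(C)C(=O)C(Cc2c(OCc3ccccc3)c(C(=O)CCC)c(OCc3ccccc3)c(C)c2OC)C1=O | intermediate
18 | 1-[3-{[2,4-bis(benzyloxy)-3-butanoyl-6-methoxy-5-methylphenyl]methyl}-2,4,6-trihydroxy-5-methylphenyl]pentan-1-one | CCCCC(=O)c1c(O)c(C)c(O)c(Cc2c(OCc3ccccc3)c(C(=O)CCC)c(OCc3ccccc3)c(C)c2OC)c1O | intermediate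
19 | 1-[3-{[3-butanoyl-2,4-dihydroxy-6-methoxy-5-methylphenyl]methyl}-2,4,6-trihydroxy-5-methylphenyl]pentan-1-one (CNP0210501.0) | CCCCC(=O)c1c(O)c(C)c(O)c(Cc2c(O)c(C(=O)CCC)c(O)c(C)c2OC)c1O | target

**Step count**

Total: 12 steps. Longest linear sequence: 10 steps (steps 1–6 and 9–12 from compound 1); steps 7 and 8 form the two-step chain branch that joins at step 9.

**Steps most likely to fail**

Step 11. The enolized chain may close along an aldol channel instead, the C8 methylene adding to the C3 carbonyl and dehydrating to a resorcinol. Methoxide may also cleave the 2-substituted 1,3-diketone by retro-Claisen fragmentation before ring A closes. The fallback makes ring A as an intact arene and joins it to ring B by Friedel–Crafts alkylation; it sets out from 1 and 8 and returns at 18. Compound 1 is acylated with pentanoyl chloride (CCCCC(=O)Cl) and AlCl3 as in step 1 to give 1-(2,4,6-trihydroxy-3-methylphenyl)pentan-1-one F1. The single free ring carbon of F1 is then alkylated by benzylic alcohol 8 with catalytic p-TsOH in CH2Cl2, through ionization of 8 to the trialkoxybenzyl cation, to give 18 ahead of step 12.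

Step 8. Proton transfer from the α-methylene of ester 11 to the dianion, followed by β-elimination that opens the dioxolane, may compete with acylation, and the product consumes dianion as it forms. The fallback is an aldol–oxidation sequence that sets out from 11 and returns at 14. Ester 11 is reduced with i-Bu2AlH in CH2Cl2 at −78 °C to 2-(2-butyl-1,3-dioxolan-2-yl)acetaldehyde F2. Dianion 13 adds to F2 at −78 °C to give methyl 6-(2-butyl-1,3-dioxolan-2-yl)-5-hydroxy-2-methyl-3-oxohexanoate F3 as a diastereomer mixture. Oxidation of the secondary alcohol with Dess–Martin periodinane buffered by NaHCO3 gives 14, and the route resumes at step 9.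

Step 9. The diketone enolate may undergo O-alkylation, double alkylation or attack at C2, the 3,5-dioxo ester may lactonize to a pyranone under base, and bromide 9 may be lost by ionization and hydrolysis. The fallback is a reductive Knoevenagel alkylation, which can only give C-monoalkylation and needs no halide; it sets out from 7 and 14 and returns at 15. Aldehyde 7 and diketone 14 are condensed under L-proline catalysis in CH2Cl2 or EtOH in the presence of Hantzsch ester (diethyl 2,6-dimethyl-1,4-dihydropyridine-3,5-dicarboxylate). The alkylidene diketone methyl 4-{[2,4-bis(benzyloxy)-3-butanoyl-6-methoxy-5-methylphenyl]methylidene}-6-(2-butyl-1,3-dioxolan-2-yl)-2-methyl-3,5-dioxohexanoate F4 forms at C4 and is reduced in the flask by hydride transfer to its β-carbon, giving 15. The route resumes at step 10, and steps 5 and 6 are then not needed.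

**Further compounds**

F1 | step 11 | 1-(2,4,6-trihydroxy-3-methylphenyl)pentan-1-one | CCCCC(=O)c1c(O)cc(O)c(C)c1O
F2 | step 8 | 2-(2-butyl-1,3-dioxolan-2-yl)acetaldehyde | CCCCC1(CC=O)OCCO1
F3 | step 8 | methyl 6-(2-butyl-1,3-dioxolan-2-yl)-5-hydroxy-2-methyl-3-oxohexanoate (diastereomer mixture) | COC(=O)C(C)C(=O)CC(O)CC1(CCCC)OCCO1
F4 | step 9 | methyl 4-{[2,4-bis(benzyloxy)-3-butanoyl-6-methoxy-5-methylphenyl]methylidene}-6-(2-butyl-1,3-dioxolan-2-yl)-2-methyl-3,5-dioxohexanoate (alkene isomer mixture) | COC(=O)C(C)C(=O)C(=Cc1c(OCc2ccccc2)c(C(=O)CCC)c(OCc2ccccc2)c(C)c1OC)C(=O)CC1(CCCC)OCCO1
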